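**Retrosynthetic overview**
- Labels: ring A and ring D are the two 3-methoxyphenyl rings. Ring B is the catechol with the chain on C1, O on C3/C4 and the biaryl bond on C5. Ring C is the catechol with the biaryl bond on C1', O on C3'/C4' and the chain on C6'.
- Isoplagilin comes from global O-debenzylation of its tetrabenzyl ether. All four benzene rings are bought, so no ring is formed in the route.
- Key disconnection: both carbon substituents of ring C are removed at once, the C6'–CH2 bond to the ring D phenethyl unit and the C1'–C5 biaryl bond. This leads to the ring A–B aryl Grignard, 4,5-bis(benzyloxy)benzyne and 3-methoxyphenethyl bromide.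
- Enabling feature: in ring C the two carbon substituents sit on the adjacent atoms C1'/C6' and the two oxygens on C3'/C4', each carbon para to one oxygen. Ring C stripped of its carbon groups is therefore a twofold symmetric aryne. Arylmagnesiation has no regiochemical choice and places Mg exactly on C6', ready for alkylation.
- The ring A–B bromide comes from 3-bromo-4,5-dihydroxybenzaldehyde (benzylation, Horner–Wadsworth–Emmons olefination, diimide). The aryne precursor comes from 4,5-dibromocatechol (benzylation).

Key step: step 5

Remark: the target has no stereocentre. Its biaryl axis carries only two ortho substituents (O on ring B, CH2 on ring C), so it is taken as freely rotating and no stereocontrol is planned.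

**Step 1**
Reactants: 1 3-bromo-4,5-dihydroxybenzaldehyde
Product: 2 3,4-bis(benzyloxy)-5-bromobenzaldehyde
Conditions: BnBr (2.4 equiv), K2CO3, DMF, 60 °C
Reagents that add atoms: benzyl bromide, BrCc1ccccc1
Why: Williamson ether synthesis alkylates both catechol phenoxides without touching the aldehyde or the aryl bromide, and benzyl is chosen because it can later be removed beside the two aryl methyl ethers.

**Step 2**
Reactants: 2 3,4-bis(benzyloxy)-5-bromobenzaldehyde; 3 diethyl (3-methoxybenzyl)phosphonate
Product: 4 (E)-1,2-bis(benzyloxy)-3-bromo-5-[2-(3-methoxyphenyl)ethenyl]benzene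
Conditions: KOtBu, THF, 0 °C to rt
Reagents that add atoms: none
Why: Horner–Wadsworth–Emmons olefination of a non-enolisable aromatic aldehyde with a benzylic phosphonate anion should give the E-stilbene, whose geometry does not matter because the double bond is saturated in step 3.

**Step 3**
Reactants: 4 (E)-1,2-bis(benzyloxy)-3-bromo-5-[2-(3-methoxyphenyl)ethenyl]benzene
Product: 5 1,2-bis(benzyloxy)-3-bromo-5-[2-(3-methoxyphenyl)ethyl]benzene
Conditions: TsNHNH2 (excess, in portions), NaOAc, DME/H2O, reflux
Reagents that add atoms: none
Why: Diimide reduction (concerted syn transfer of two hydrogens from HN=NH made in the flask) saturates the C=C bond and spares the C–Br bond and the benzyl ethers, which hydrogenation over palladium would cleave.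

**Step 4**
Reactants: 6 4,5-dibromobenzene-1,2-diol
Product: 7 1,2-bis(benzyloxy)-4,5-dibromobenzene
Conditions: BnBr (2.4 equiv), K2CO3, DMF, 60 °C
Reagents that add atoms: benzyl bromide, BrCc1ccccc1
Why: Williamson ether synthesis on the symmetric catechol gives the symmetric aryne precursor with the same protecting group as in 5, so that one final operation frees all four phenols.

**Step 5**
Reactants: 5 1,2-bis(benzyloxy)-3-bromo-5-[2-(3-methoxyphenyl)ethyl]benzene; 7 1,2-bis(benzyloxy)-4,5-dibromobenzene; 8 1-(2-bromoethyl)-3-methoxybenzene
Product: 13 tetra-O-benzylisoplagilin, via ring B aryl Grignard 9 (not isolated), via bromoaryl Grignard 10 (not isolated), via symmetric aryne 11 (not isolated), via biaryl Grignard 12 (not isolated)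
Conditions: 5, Mg turnings (3 equiv), THF, 60 °C; then 7 (1.1 equiv) in THF added over 2 h, 60 °C; cannula filtration from residual Mg; then 8 (1.5 equiv), Li2CuCl4 (5 mol %), NMP, 0 °C to rt
Reagents that add atoms: none
Why: Mg inserts into the C–Br bond of 5 to give 9, then into one C–Br bond of slowly added 7 to give 10, which loses MgBr2 at 60 °C to aryne 11; 9 adds across the strained triple bond (forming the C5–C1' biaryl bond) and thereby places magnesium on the neighbouring ring C carbon C6' (12). Li2CuCl4 is reduced by 12 to a monovalent copper aryl species that displaces bromide from the primary carbon of 8 by SN2-type oxidative addition and reductive elimination, which forms the C6'–CH2 bond and completes the whole carbon skeleton. The closest known reaction type is the one-pot addition of aryl Grignard reagents to benzynes made from 1,2-dihaloarenes and Mg, with copper-catalysed capture of the resulting biphenyl-2-ylmagnesium halide by an electrophile (the standard entry to dialkylbiarylphosphine ligands), joined to the copper-catalysed Kumada-type coupling of aryl Grignard reagents with primary alkyl bromides. No ring is closed and no stereocentre is made. Regioselectivity needs no control because 11 is twofold symmetric (each aryne carbon is para to one benzyloxy group), so either mode of addition gives the same 12. Chemoselectivity is needed twice: 9 rather than 10 or 12 must capture 11, which slow addition of 7 to preformed 9 and the greater hindrance of 12 should secure, and substitution must beat E2 elimination of 8, which copper catalysis at 0 °C and the removal of residual Mg before 8 is added should secure.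

**Step 6**
Reactants: 13 tetra-O-benzylisoplagilin
Product: 14 isoplagilin
Conditions: H2 (1 atm), 10% Pd/C, EtOAc/MeOH, rt; filtration and concentration under argon
Reagents that add atoms: none
Why: Catalytic hydrogenolysis cleaves the four benzylic C–O bonds while the aryl methyl ethers and the saturated ethylene bridges are inert, so both catechols are released in one operation.

**Compound list**
1 | 3-bromo-4,5-dihydroxybenzaldehyde | O=Cc1cc(O)c(O)c(Br)c1 | starting material
2 | 3,4-bis(benzyloxy)-5-bromobenzaldehyde | O=Cc1cc(OCc2ccccc2)c(OCc2ccccc2)c(Br)c1 | intermediate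
3 | diethyl (3-methoxybenzyl)phosphonate | CCOP(=O)(Cc1cccc(OC)c1)OCC | starting material
4 | (E)-1,2-bis(benzyloxy)-3-bromo-5-[2-(3-methoxyphenyl)ethenyl]benzene | COc1cccc(/C=C/c2cc(OCc3ccccc3)c(OCc3ccccc3)c(Br)c2)c1 | intermediate
5 | 1,2-bis(benzyloxy)-3-bromo-5-[2-(3-methoxyphenyl)ethyl]benzene | COc1cccc(CCc2cc(OCc3ccccc3)c(OCc3ccccc3)c(Br)c2)c1 | intermediate
6 | 4,5-dibromobenzene-1,2-diol | Oc1cc(Br)c(Br)cc1O | starting material
7 | 1,2-bis(benzyloxy)-4,5-dibromobenzene | Brc1cc(OCc2ccccc2)c(OCc2ccccc2)cc1Br | intermediate
8 | 1-(2-bromoethyl)-3-methoxybenzene | COc1cccc(CCBr)c1 | starting material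
9 | {2,3-bis(benzyloxy)-5-[2-(3-methoxyphenyl)ethyl]phenyl}magnesium bromide | COc1cccc(CCc2cc(OCc3ccccc3)c(OCc3ccccc3)c([Mg]Br)c2)c1 | intermediate
10 | [4,5-bis(benzyloxy)-2-bromophenyl]magnesium bromide | Br[Mg]c1cc(OCc2ccccc2)c(OCc2ccccc2)cc1Br | intermediate
11 | 4,5-bis(benzyloxy)benzyne (1,2-didehydro-4,5-bis(benzyloxy)benzene) | C1(OCc2ccccc2)=CC#CC=C1OCc1ccccc1 | intermediate
12 | {2',3',4,5-tetrakis(benzyloxy)-5'-[2-(3-methoxyphenyl)ethyl]biphenyl-2-yl}magnesium bromide | COc1cccc(CCc2cc(OCc3ccccc3)c(OCc3ccccc3)c(-c3cc(OCc4ccccc4)c(OCc4ccccc4)cc3[Mg]Br)c2)c1 | intermediate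
13 | tetra-O-benzylisoplagilin, 2,3,4',5'-tetrakis(benzyloxy)-2',5-bis[2-(3-methoxyphenyl)ethyl]biphenyl | COc1cccc(CCc2cc(OCc3ccccc3)c(OCc3ccccc3)c(-c3cc(OCc4ccccc4)c(OCc4ccccc4)cc3CCc3cccc(OC)c3)c2)c1 | intermediate
14 | isoplagilin | COc1cccc(CCc2cc(O)c(O)c(-c3cc(O)c(O)cc3CCc3cccc(OC)c3)c2)c1 | target

**Step count**
- Total step count: 6.
- Longest linear sequence: 5 (steps 1, 2, 3, 5, 6).

**Steps most likely to fail**

**Step 5.**
- Risk: the aryne may be consumed by addition of 10 or 12 instead of 9 (oligomerisation). The hindered Grignard 12 may also act as a base on 8, giving E2 elimination with protonation of C6'.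
- Fallback: it sets out from 5 and 7 and comes back at 13. It gives up the aryne and reverses the polarity at the C6'–CH2 bond.
- Miyaura borylation of 5 (B2pin2, PdCl2(dppf), KOAc, dioxane, 90 °C) should give 2-{2,3-bis(benzyloxy)-5-[2-(3-methoxyphenyl)ethyl]phenyl}-4,4,5,5-tetramethyl-1,3,2-dioxaborolane F1.
- Mono Suzuki–Miyaura coupling with an excess of the symmetric dibromide 7 (Pd(PPh3)4, K2CO3, toluene/EtOH/H2O, 80 °C) should give 2',3',4,5-tetrakis(benzyloxy)-2-bromo-5'-[2-(3-methoxyphenyl)ethyl]biphenyl F2. Its remaining bromide is shielded by the new ortho aryl group.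
- Hydroboration of commercial 3-methoxystyrene with 9-BBN-H (THF, rt) should give 9-[2-(3-methoxyphenyl)ethyl]-9-borabicyclo[3.3.1]nonane F3.
- B-alkyl Suzuki–Miyaura coupling of F2 with F3 (PdCl2(dppf), aqueous K3PO4, THF/DMF, 60 °C) should then give 13.

**Step 3.**
- Risk: diimide may disproportionate faster than it reduces the conjugated 1,2-diaryl alkene. Saturation would then stall and leave alkene and alkane that are hard to separate.
- Fallback: it sets out from 2 and comes back at 5, and it never makes the alkene.
- Addition of commercial 3-methoxybenzylmagnesium chloride to 2 (THF, 0 °C) should give racemic 1-[3,4-bis(benzyloxy)-5-bromophenyl]-2-(3-methoxyphenyl)ethanol F4.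
- Ionic deoxygenation of F4 (Et3SiH, TFA, CH2Cl2, 0 °C) passes through the benzylic cation stabilised by the para benzyloxy group and should give 5.

**Step 6.**
- Risk: hydrogenolysis may stall at the benzyl ether that flanks the biaryl axis. The liberated catechols may also be oxidised by air to o-quinones during removal of the catalyst.
- Fallback: it sets out from 13 and comes back at 14. It replaces reduction by Lewis acid cleavage.
- BCl3 with pentamethylbenzene as cation scavenger (CH2Cl2, −78 °C, methanol quench) should remove benzyl selectively beside the aryl methyl ethers without any heterogeneous catalyst.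
- No new compound is made on this way (entry F0).

**Further compounds**
F1 | step 5 | 2-{2,3-bis(benzyloxy)-5-[2-(3-methoxyphenyl)ethyl]phenyl}-4,4,5,5-tetramethyl-1,3,2-dioxaborolane | COc1cccc(CCc2cc(OCc3ccccc3)c(OCc3ccccc3)c(B3OC(C)(C)C(C)(C)O3)c2)c1
F2 | step 5 | 2',3',4,5-tetrakis(benzyloxy)-2-bromo-5'-[2-(3-methoxyphenyl)ethyl]biphenyl | COc1cccc(CCc2cc(OCc3ccccc3)c(OCc3ccccc3)c(-c3cc(OCc4ccccc4)c(OCc4ccccc4)cc3Br)c2)c1
F3 | step 5 | 9-[2-(3-methoxyphenyl)ethyl]-9-borabicyclo[3.3.1]nonane | COc1cccc(CCB2C3CCCC2CCC3)c1
F4 | step 3 | 1-[3,4-bis(benzyloxy)-5-bromophenyl]-2-(3-methoxyphenyl)ethanol (racemic) | COc1cccc(CC(O)c2cc(OCc3ccccc3)c(OCc3ccccc3)c(Br)c2)c1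
F0 | step 6 | none | none
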